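**Retrosynthetic overview**
- The target comes from Felkin–Anh reduction of an (R)-α-aryloxy aryl ketone, itself made by aryl-Grignard acyl substitution on a tertiary lactamide.
- Two such lactamide arms are carried on one piperazine (a bis-amide). The piperazine is the leaving group of the Grignard step, so every earlier operation runs two-directionally with two equivalents of each partner.
- The oxolane C–aryl bond is made by arylzinc addition to a 2-sulfonyl oxolane (oxocarbenium ion; aryl enters trans to the aryl already on the ring).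
- Both oxolane rings are closed together in one Rh-catalysed branched hydroformylation–hemiacetalisation of a bis(homoallylic alcohol). These are the only rings made; the arene rings and the piperazine are bought.
- The bis(homoallylic alcohol) comes from double (Z)-crotylboration of a bis-aldehyde, made by double Mitsunobu etherification of vanillin with bis(lactoyl)piperazine (from L-lactide and piperazine, 1:1).

Assumption: the target is the single isomer drawn, i.e. the (2S,3R,4R,5S)-oxolane with a (1R,2R) (threo) side chain; a reagent made in the flask is counted inside the step that uses it; where a step consumes two equivalents of a numbered partner, the second equivalent is entered under "Reagents that add atoms".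

**Step 1**
Reactants: 1 (3S,6S)-3,6-dimethyl-1,4-dioxane-2,5-dione (L-lactide); 2 piperazine
Product: 3 1,4-bis[(2S)-2-hydroxypropanoyl]piperazine
Conditions: 1 (1.0 equiv), 2 (1.0 equiv), toluene, rt, 2 h, then 100 °C, 16 h
Reagents that add atoms: none
Why: Two-fold ester aminolysis (amide formation), in which one N–H opens the dilactone to a lactyl-lactamide and a further N–H cleaves the remaining α-acyloxy-activated ester, so a 1:1 mixture converges on the bis-amide with both lactate stereocentres untouched.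

**Step 2**
Reactants: 3 1,4-bis[(2S)-2-hydroxypropanoyl]piperazine; 4 vanillin (two equivalents)
Product: 5 1,4-bis[(2R)-2-(4-formyl-2-methoxyphenoxy)propanoyl]piperazine
Conditions: 4 (2.2 equiv), PPh3 (2.4 equiv), DIAD (2.4 equiv), THF, 0 °C → rt
Reagents that add atoms: vanillin (second equivalent of 4), COc1cc(C=O)ccc1O
Why: Double Mitsunobu etherification, in which the acidic phenol displaces each activated carbinol by SN2 with inversion, turning each (S)-centre into the (R)-aryloxy centre of the side chain while the aldehydes stay untouched.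

**Step 3**
Reactants: 5 1,4-bis[(2R)-2-(4-formyl-2-methoxyphenoxy)propanoyl]piperazine; 6 cis-2-butene (two equivalents)
Product: 7 1,4-bis{(2R)-2-[4-((1S,2R)-1-hydroxy-2-methylbut-3-en-1-yl)-2-methoxyphenoxy]propanoyl}piperazine
Conditions: 6, KOtBu, n-BuLi, THF, −78 → −45 °C; (−)-Ipc2BOMe, −78 °C; BF3·OEt2; 5, −78 °C; then aq. NaOH, H2O2
Reagents that add atoms: cis-2-butene (second equivalent of 6), C/C=C\C
Why: Brown asymmetric (Z)-crotylboration through a closed chair transition state, where the Z-geometry gives the syn carbinol/methyl pair and the isopinocampheyl groups of the (+)-α-pinene series direct addition to the Si face of each aldehyde, setting (1S,2R) in both arms (amides are inert, and the two-fold reaction sends most of the minor enantiomer into a separable heterochiral diastereomer).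

**Step 4**
Reactants: 7 1,4-bis{(2R)-2-[4-((1S,2R)-1-hydroxy-2-methylbut-3-en-1-yl)-2-methoxyphenoxy]propanoyl}piperazine
Product: 9 1,4-bis{(2R)-2-[4-((2S,3R,4R)-5-hydroxy-3,4-dimethyloxolan-2-yl)-2-methoxyphenoxy]propanoyl}piperazine (bis-lactol; anomer mixture), via bis(γ-hydroxy aldehyde) 8 (not isolated)
Conditions: Rh(CO)2(acac) (2 mol %), Ph2POMe (20 mol %), CO/H2 (1:1, 20 bar), THF, 4 Å MS, 40 °C
Reagents that add atoms: carbon monoxide (one molecule per arm), [C-]#[O+]
Why: Directed branched hydroformylation in which Ph2POMe exchanges reversibly with each carbinol OH and delivers rhodium to the internal alkene carbon through a six-membered chelate, placing the new methyl anti to the allylic methyl (any cis epimer equilibrates through the open aldehyde), after which each γ-hydroxy aldehyde closes to its cyclic hemiacetal, so both oxolane rings form in this one operation.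

**Step 5**
Reactants: 9 1,4-bis{(2R)-2-[4-((2S,3R,4R)-5-hydroxy-3,4-dimethyloxolan-2-yl)-2-methoxyphenoxy]propanoyl}piperazine
Product: 10 1,4-bis{(2R)-2-[4-((2S,3R,4R)-3,4-dimethyl-5-(phenylsulfonyl)oxolan-2-yl)-2-methoxyphenoxy]propanoyl}piperazine (mixture at the sulfonyl carbon)
Conditions: PhSO2H, CaCl2, CH2Cl2, rt
Reagents that add atoms: benzenesulfinic acid (one molecule per arm), O=S(O)c1ccccc1
Why: Ley exchange of the anomeric hydroxyl for sulfinate through the oxocarbenium ion (hemiacetal to 2-sulfonyl cyclic ether), giving a stable oxocarbenium precursor without touching the ring stereocentres.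

**Step 6**
Reactants: 10 1,4-bis{(2R)-2-[4-((2S,3R,4R)-3,4-dimethyl-5-(phenylsulfonyl)oxolan-2-yl)-2-methoxyphenoxy]propanoyl}piperazine; 11 (3,4-dimethoxyphenyl)magnesium bromide (two equivalents)
Product: 12 1,4-bis{(2R)-2-[4-((2S,3R,4R,5S)-5-(3,4-dimethoxyphenyl)-3,4-dimethyloxolan-2-yl)-2-methoxyphenoxy]propanoyl}piperazine
Conditions: 11 (6 equiv), ZnBr2 (6 equiv), THF, 0 °C → rt; then aq. NH4Cl
Reagents that add atoms: (3,4-dimethoxyphenyl)magnesium bromide (second equivalent of 11), COc1ccc([Mg]Br)cc1OC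
Why: Substitution of a 2-sulfonyl cyclic ether by an arylzinc, in which zinc ionises the sulfone and the aryl group adds to the envelope oxocarbenium ion by inside attack, cis to the adjacent methyl and anti to the remote methyl and aryl groups, giving the 2,5-trans-diaryl, aryl/methyl-cis oxolane (the new centre is S in each arm); arylzinc does not attack the amides.

**Step 7**
Reactants: 12 1,4-bis{(2R)-2-[4-((2S,3R,4R,5S)-5-(3,4-dimethoxyphenyl)-3,4-dimethyloxolan-2-yl)-2-methoxyphenoxy]propanoyl}piperazine; 11 (3,4-dimethoxyphenyl)magnesium bromide (two equivalents)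
Product: 14 (2R)-1-(3,4-dimethoxyphenyl)-2-{4-[(2S,3R,4R,5S)-5-(3,4-dimethoxyphenyl)-3,4-dimethyloxolan-2-yl]-2-methoxyphenoxy}propan-1-one (two molecules per molecule of 12), via bis(bromomagnesium hemiaminalate) 13 (not isolated)
Conditions: 11 (5 equiv), THF, −20 → 0 °C; then cold aq. NH4Cl
Reagents that add atoms: (3,4-dimethoxyphenyl)magnesium bromide (second equivalent of 11), COc1ccc([Mg]Br)cc1OC
Why: Nucleophilic acyl substitution of a tertiary α-alkoxy amide by a Grignard reagent (morpholine-amide/Weinreb-type behaviour), where the chelated tetrahedral adduct resists over-addition and collapses on the acidic quench to two aryl ketones and piperazine with the α-aryloxy centre preserved.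

**Step 8**
Reactants: 14 (2R)-1-(3,4-dimethoxyphenyl)-2-{4-[(2S,3R,4R,5S)-5-(3,4-dimethoxyphenyl)-3,4-dimethyloxolan-2-yl]-2-methoxyphenoxy}propan-1-one
Product: 15 (1R,2R)-1-(3,4-dimethoxyphenyl)-2-{4-[(2S,3R,4R,5S)-5-(3,4-dimethoxyphenyl)-3,4-dimethyloxolan-2-yl]-2-methoxyphenoxy}propan-1-ol (target)
Conditions: KBH(s-Bu)3, THF, −78 °C; then aq. NaOH, H2O2
Reagents that add atoms: none
Why: Felkin–Anh (polar) controlled ketone reduction, in which a bulky hydride with a weakly chelating potassium counter-ion attacks anti to the aryloxy group and gives the threo (1R,2R) alcohol by 1,2-induction.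

**Compound list**
1 | (3S,6S)-3,6-dimethyl-1,4-dioxane-2,5-dione (L-lactide) | C[C@H]1C(=O)O[C@H](C(=O)O1)C | starting material
2 | piperazine | C1CNCCN1 | starting material
3 | 1,4-bis[(2S)-2-hydroxypropanoyl]piperazine | C[C@H](O)C(=O)N1CCN(CC1)C(=O)[C@H](C)O | intermediate
4 | vanillin | COc1cc(C=O)ccc1O | starting material
5 | 1,4-bis[(2R)-2-(4-formyl-2-methoxyphenoxy)propanoyl]piperazine | COc1cc(C=O)ccc1O[C@H](C)C(=O)N1CCN(CC1)C(=O)[C@@H](C)Oc1ccc(C=O)cc1OC | intermediate
6 | cis-2-butene | C/C=C\C | starting material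
7 | 1,4-bis{(2R)-2-[4-((1S,2R)-1-hydroxy-2-methylbut-3-en-1-yl)-2-methoxyphenoxy]propanoyl}piperazine | COc1cc([C@@H](O)[C@H](C)C=C)ccc1O[C@H](C)C(=O)N1CCN(CC1)C(=O)[C@@H](C)Oc1ccc([C@@H](O)[C@H](C)C=C)cc1OC | intermediate
8 | 1,4-bis{(2R)-2-[4-((1S,2R,3R)-1-hydroxy-2,3-dimethyl-4-oxobutyl)-2-methoxyphenoxy]propanoyl}piperazine | COc1cc([C@@H](O)[C@H](C)[C@@H](C)C=O)ccc1O[C@H](C)C(=O)N1CCN(CC1)C(=O)[C@@H](C)Oc1ccc([C@@H](O)[C@H](C)[C@@H](C)C=O)cc1OC | intermediate (not isolated)
9 | 1,4-bis{(2R)-2-[4-((2S,3R,4R)-5-hydroxy-3,4-dimethyloxolan-2-yl)-2-methoxyphenoxy]propanoyl}piperazine | COc1cc([C@H]2OC(O)[C@H](C)[C@H]2C)ccc1O[C@H](C)C(=O)N1CCN(CC1)C(=O)[C@@H](C)Oc1ccc([C@H]2OC(O)[C@H](C)[C@H]2C)cc1OC | intermediate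
10 | 1,4-bis{(2R)-2-[4-((2S,3R,4R)-3,4-dimethyl-5-(phenylsulfonyl)oxolan-2-yl)-2-methoxyphenoxy]propanoyl}piperazine | COc1cc([C@H]2OC(S(=O)(=O)c3ccccc3)[C@H](C)[C@H]2C)ccc1O[C@H](C)C(=O)N1CCN(CC1)C(=O)[C@@H](C)Oc1ccc([C@H]2OC(S(=O)(=O)c3ccccc3)[C@H](C)[C@H]2C)cc1OC | intermediate
11 | (3,4-dimethoxyphenyl)magnesium bromide | COc1ccc([Mg]Br)cc1OC | starting material
12 | 1,4-bis{(2R)-2-[4-((2S,3R,4R,5S)-5-(3,4-dimethoxyphenyl)-3,4-dimethyloxolan-2-yl)-2-methoxyphenoxy]propanoyl}piperazine | COc1cc([C@H]2O[C@H](c3ccc(OC)c(OC)c3)[C@H](C)[C@H]2C)ccc1O[C@H](C)C(=O)N1CCN(CC1)C(=O)[C@@H](C)Oc1ccc([C@H]2O[C@H](c3ccc(OC)c(OC)c3)[C@H](C)[C@H]2C)cc1OC | intermediate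
13 | bis(bromomagnesium hemiaminalate) from double aryl addition to 12 | COc1cc([C@H]2O[C@H](c3ccc(OC)c(OC)c3)[C@H](C)[C@H]2C)ccc1O[C@H](C)C(O[Mg]Br)(c1ccc(OC)c(OC)c1)N1CCN(CC1)C(O[Mg]Br)(c1ccc(OC)c(OC)c1)[C@@H](C)Oc1ccc([C@H]2O[C@H](c3ccc(OC)c(OC)c3)[C@H](C)[C@H]2C)cc1OC | intermediate (not isolated)
14 | (2R)-1-(3,4-dimethoxyphenyl)-2-{4-[(2S,3R,4R,5S)-5-(3,4-dimethoxyphenyl)-3,4-dimethyloxolan-2-yl]-2-methoxyphenoxy}propan-1-one | COc1ccc(C(=O)[C@@H](C)Oc2ccc([C@H]3O[C@H](c4ccc(OC)c(OC)c4)[C@H](C)[C@H]3C)cc2OC)cc1OC | intermediate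
15 | (1R,2R)-1-(3,4-dimethoxyphenyl)-2-{4-[(2S,3R,4R,5S)-5-(3,4-dimethoxyphenyl)-3,4-dimethyloxolan-2-yl]-2-methoxyphenoxy}propan-1-ol | COc1ccc([C@@H](O)[C@@H](C)Oc2ccc([C@H]3O[C@H](c4ccc(OC)c(OC)c4)[C@H](C)[C@H]3C)cc2OC)cc1OC | target

**Totals**
Total step count: 8. Longest linear sequence: 8 steps (1 → 3 → 5 → 7 → 9 → 10 → 12 → 14 → 15).

**Steps most likely to fail**

Step 4 (branched regiochemistry and anti induction in the double hydroformylation). The fallback sets out from 7. Silylation (Et3SiCl, imidazole) gives the bis(triethylsilyl ether) F1. Tsuji–Wacker oxidation (PdCl2, CuCl, O2, DMF–H2O) gives the bis(methyl ketone) F2. Wittig methoxymethylenation with salt-free Ph3P=CHOMe at low temperature, to spare the α-methyl ketone centre, gives the bis(enol ether) F3. Dilute HCl in THF then removes the silyl groups and unmasks the aldehydes; the γ-hydroxy aldehyde 8 closes and the centre next to the anomeric carbon equilibrates to the trans-dimethyl hemiacetal, so the route is rejoined at 9.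

Step 6 (face selectivity or elimination in the arylzinc substitution).

Step 8 (threo/erythro ratio of the ketone reduction). The fallback sets out from 12 and avoids the ketone. Cp2Zr(H)Cl reduces each tertiary amide to the aldehyde, giving two molecules of (2R)-2-{4-[(2S,3R,4R,5S)-5-(3,4-dimethoxyphenyl)-3,4-dimethyloxolan-2-yl]-2-methoxyphenoxy}propanal F4 and piperazine. Addition of 11 in CH2Cl2 at −78 °C with MgBr2·OEt2 proceeds under Cram-chelate control (magnesium held between the aldehyde oxygen and the guaiacyl ether oxygens) and gives the threo alcohol directly, rejoining the route at 15.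

**Further compounds**
F1 | step 4 | 1,4-bis{(2R)-2-[4-((1S,2R)-2-methyl-1-(triethylsilyloxy)but-3-en-1-yl)-2-methoxyphenoxy]propanoyl}piperazine | COc1cc([C@@H](O[Si](CC)(CC)CC)[C@H](C)C=C)ccc1O[C@H](C)C(=O)N1CCN(CC1)C(=O)[C@@H](C)Oc1ccc([C@@H](O[Si](CC)(CC)CC)[C@H](C)C=C)cc1OC
F2 | step 4 | 1,4-bis{(2R)-2-[4-((1S,2S)-2-methyl-3-oxo-1-(triethylsilyloxy)butyl)-2-methoxyphenoxy]propanoyl}piperazine | COc1cc([C@@H](O[Si](CC)(CC)CC)[C@H](C)C(C)=O)ccc1O[C@H](C)C(=O)N1CCN(CC1)C(=O)[C@@H](C)Oc1ccc([C@@H](O[Si](CC)(CC)CC)[C@H](C)C(C)=O)cc1OC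
F3 | step 4 | 1,4-bis{(2R)-2-[4-((1S,2R)-4-methoxy-2,3-dimethyl-1-(triethylsilyloxy)but-3-en-1-yl)-2-methoxyphenoxy]propanoyl}piperazine (E/Z mixture) | COc1cc([C@@H](O[Si](CC)(CC)CC)[C@H](C)C(C)=COC)ccc1O[C@H](C)C(=O)N1CCN(CC1)C(=O)[C@@H](C)Oc1ccc([C@@H](O[Si](CC)(CC)CC)[C@H](C)C(C)=COC)cc1OC
F4 | step 8 | (2R)-2-{4-[(2S,3R,4R,5S)-5-(3,4-dimethoxyphenyl)-3,4-dimethyloxolan-2-yl]-2-methoxyphenoxy}propanal | O=C[C@@H](C)Oc1ccc([C@H]2O[C@H](c3ccc(OC)c(OC)c3)[C@H](C)[C@H]2C)cc1OC
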